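The data come from a simulation with constants of no real substance; scatter was added.

In fractions of the starting material charged, the target read in the north run falls from 7.4% at 20.0 s to 2.2% at 80.0 s, and the target read in the west run falls from 21.9% at 30.0 s to 12.0% at 80.0 s.

| flask | starting material | partner | second substrate | remark | time |
|---|---|---|---|---|---|
| west | 26 mM | 24 mM | 40 mM | run made earlier |  |
| north | 250 mM | 24 mM | 40 mM | run made earlier |  |
| spring | 20 mM | 24.0 mM | 40.0 mM |  | 2.0 min |
| noon | 60 mM | 24.0 mM | 40.0 mM |  | 2.0 min |
| summer | 200 mM | 24.0 mM | 40.0 mM |  | 2.0 min |

| run | time / s | target / % |
|---|---|---|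
| west | 10.0 | 14.6 |
| west | 15.0 | 19.3 |
| west | 30.0 | 21.9 |
| west | 50.0 | 18.0 |
| west | 60.0 | 16.3 |
| west | 80.0 | 12.0 |
| north | 10.0 | 6.8 |
| north | 12.0 | 7.1 |
| north | 20.0 | 7.4 |
| north | 30.0 | 5.5 |
| north | 50.0 | 3.1 |
| north | 80.0 | 2.2 |

(each reading ± 0.5 percentage points)

- the earlier runs were read with a standard deviation of 0.5 percentage points
- steps thought possible: target <-> isomer of the product; starting material + second substrate -> cross product; starting material + partner -> target; target -> over-reaction product; second substrate + partner -> second product
- "hardly changes" means that all values lie within two and a half points (for a concentration: within two and a half percent of the largest)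

- [target] at the end for spring, noon, summer, in this order
- the shape of the row from first to last (rises, then falls / falls all the way / falls, then rises / hardly changes / rises all the way)

From these north readings, with their scatter, comes a reading of the target's lifetime 49.5 s, the time in which the target reading shrinks by a factor of e. The same reading in the west run is longer, 83.1 s. Counting lifetimes from each highest reading to 2.0 min, and keeping each run's fraction, this reckoning of our own puts spring near 1.48 mM from the west run and summer near 1.96 mM from the north run. It gives no number for noon.

The forecast gives 1.5 mM, 2.7 mM and 3.3 mM, so its shape is "rises all the way": “The row rises throughout, flattening at high starting material.”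

The flask gives 1.26 mM, 3.03 mM and 1.96 mM, so the shape is "rises, then falls", with summer below noon.

    target ⇌ isomer of the product (K = 8.50, k = 0.00690 s⁻¹)
    starting material + second substrate → cross product (k = 0.610 M⁻¹ s⁻¹)
    starting material + partner → target (k = 0.980 M⁻¹ s⁻¹)
    target → over-reaction product (k = 0.0160 s⁻¹)
    second substrate + partner → second product (k = 0.0210 M⁻¹ s⁻¹)

In summer, partner, the limiting reagent there, stands at 0.0195% of its charge at 1.00 min, and over the next minute the target goes from 3.56% to 0.980%, where the lifetime counts 1.06%. In spring, the target over the same minute goes from 17.1% to 6.32%, above the counted 5.07%, and in spring the target is made 2.05 times faster than it is used up at 0.271 min, but at 2.00 min it is made at 0.158 of the rate at which it is then used up.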